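Numbering: ring B = C1–C5 (C3 bears CH3 and Cl, C4 bears Br), C6 = spiro atom, ring A = C7(=C14H2)–C8(OH)–C9=C10(Br)–C11(CH3)2; the two faces of ring B are called the C7 face and the C11 face. Ring A has oxygen on C8 and a vinyl bromide (a masked carbonyl) on C10, either side of C9, so it is a disguised cyclohexane-1,3-dione with C10 next to the gem-dimethyl carbon C11.
Retrosynthesis: C8–OH and C7=C14 go back to the C8 ketone, C3–Cl/C4–Br to the C3=C4 alkene, and C10–Br to the 1,3-dione. Ring A is then cut at C9–C10 (Claisen acylation of a methyl ketone by the C10 ester), the chain at C7–C8 (Wittig), ring B at C5–C6 and C1–C2 (Diels–Alder), and finally C6–C1 and C11–C6 (methylenation, allylation of methyl isobutyrate).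
Forward: ring B is made first by Diels–Alder reaction of isoprene with a 2-substituted acrolein, the C7 aldehyde is extended to the methyl ketone, and ring A is closed by Claisen cyclisation. The dione is then taken to the C10 bromo-enone, the ring-B halides, the exocyclic methylene and the C8 alcohol.
Stereochemistry: C6 comes from a catalyst-controlled Diels–Alder reaction and C8 from a CBS reduction. C3 and C4 are relayed from C6: C11 sits equatorial and C7 axial on ring B, so diaxial epoxide hydrolysis followed by two neighbouring-group-assisted substitutions should give the trans-diequatorial Br/Cl pair, which a direct anti addition of BrCl is not expected to give.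

Key step: step 6

Assumption (step 4): the (R)-configured oxazaborolidinium catalyst is taken to give the (1R)-aldehyde, by analogy with other 2-substituted acroleins; if the sense proves opposite, the (S)-catalyst is used.
Assumption (step 13): in the CBS transition state the α-branched C7(=CH2) flank of the ketone acts as the large group and the C9–H flank as the small one.

Step 1
Reactants: 1 methyl isobutyrate; 2 allyl bromide
Product: 3 methyl 2,2-dimethylpent-4-enoate
Conditions: LiN(iPr)2, THF, −78 °C; then 2, −78 °C to rt
Reagents that add atoms: none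
Why: Ester enolate alkylation: LiN(iPr)2 removes the only α-hydrogen of 1 and the enolate displaces bromide from the unhindered allylic halide by SN2, forming the C11–C6 bond.

Step 2
Reactants: 3 methyl 2,2-dimethylpent-4-enoate
Product: 4 methyl 2,2-dimethyl-4-oxobutanoate
Conditions: O3, CH2Cl2, −78 °C; then Me2S, −78 °C to rt
Reagents that add atoms: ozone, O=[O+][O-]
Why: Ozonolysis with reductive work-up cleaves the terminal alkene, the only oxidisable group, to the aldehyde carbon that becomes C7.

Step 3
Reactants: 4 methyl 2,2-dimethyl-4-oxobutanoate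
Product: 5 methyl 3-formyl-2,2-dimethylbut-3-enoate
Conditions: CH2O (37% aq.), pyrrolidine (10 mol%), EtCO2H (10 mol%), iPrOH, 45 °C
Reagents that add atoms: formaldehyde, C=O
Why: Amine-catalysed Mannich α-methylenation (the enamine of 4 adds to the formaldehyde iminium ion, then the amine is eliminated) is reliable for aldehydes with a single α-CH2 and installs the dienophile double bond C6=C1.

Step 4
Reactants: 5 methyl 3-formyl-2,2-dimethylbut-3-enoate; 6 isoprene
Product: 7 methyl 2-[(1R)-1-formyl-4-methylcyclohex-3-en-1-yl]-2-methylpropanoate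
Conditions: (R)-3,3-diphenyl-1-(2-methylphenyl)tetrahydro-1H,3H-pyrrolo[1,2-c][1,3,2]oxazaborole (20 mol%), Tf2NH (17 mol%), CH2Cl2, −78 to −40 °C
Reagents that add atoms: none
Why: Enantioselective Diels–Alder reaction of a 2-substituted acrolein under protonated chiral oxazaborolidine catalysis: the activated formyl group imposes the 1,4 ("para") orientation with isoprene, and the catalyst shields one face of the bound s-trans enal, which sets the quaternary centre C6.

Step 5
Reactants: 7 methyl 2-[(1R)-1-formyl-4-methylcyclohex-3-en-1-yl]-2-methylpropanoate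
Product: 9 methyl 2-methyl-2-[(1S)-4-methyl-1-(2-oxopropyl)cyclohex-3-en-1-yl]propanoate, via enol ether 8 (not isolated)
Conditions: [Ph3PCH(OMe)CH3]Cl, KN(SiMe3)2, THF, −78 °C to rt; then 2 M HCl, THF, rt
Reagents that add atoms: (1-methoxyethyl)triphenylphosphonium chloride, COC(C)[P+](c1ccccc1)(c1ccccc1)c1ccccc1.[Cl-]; water, O
Why: Wittig reaction of the non-enolisable aldehyde with an α-methoxy ylide gives enol ether 8, and acid hydrolysis (protonation at C7, water adds at C8, methanol leaves) unmasks the methyl ketone without touching quaternary C6 or the ring alkene.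

Step 6
Reactants: 9 methyl 2-methyl-2-[(1S)-4-methyl-1-(2-oxopropyl)cyclohex-3-en-1-yl]propanoate
Product: 10 (6S)-5,5,9-trimethylspiro[5.5]undec-8-ene-2,4-dione [(6S)-chamigr-3-ene-8,10-dione]
Conditions: KOtBu (2.5 equiv), THF, 0 °C to rt; then 1 M HCl
Reagents that add atoms: none
Why: KOtBu equilibrates the ketone enolates of 9; the C9 (methyl) enolate adds to the ester carbonyl C10, methoxide leaves the tetrahedral intermediate and the new C9–C10 bond closes ring A. The closest known reaction type is the base-mediated Claisen (Dieckmann-type) cyclisation of 5-oxohexanoates to cyclohexane-1,3-diones, which is known to accept 2,2-dimethyl esters. Ring A closes by a 6-exo-trig acyl substitution. No stereocentre is formed, and C6 is quaternary and cannot epimerise. The step needs C9 rather than C7 to act as the nucleophile: the C7 enolate could only form a four-membered ring and returns by proton exchange, while deprotonation of the acidic dione pulls the reversible acylation forward. The two fully substituted carbons C6 and C11 are already bonded, so the hindered ester is held next to the enolate and no new congested bond has to be made.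

Step 7
Reactants: 10 (6S)-5,5,9-trimethylspiro[5.5]undec-8-ene-2,4-dione
Product: 11 (6S)-8-methoxychamigra-3,8-dien-10-one
Conditions: MeOH, TsOH (5 mol%), 3 Å MS, 50 °C
Reagents that add atoms: methanol, CO
Why: Acid-catalysed enol etherification of a cyclic 1,3-dione under equilibrating conditions should put the methoxy group on the less hindered C8 (next to C7H2) and leave the C10 carbonyl beside the gem-dimethyl carbon, the preference known for 4,4-dimethylcyclohexane-1,3-dione; any 10-methoxy isomer is separated and recycled by hydrolysis.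

Step 8
Reactants: 11 (6S)-8-methoxychamigra-3,8-dien-10-one
Product: 12 (6S)-10-bromochamigra-3,9-dien-8-one
Conditions: (COBr)2, CH2Cl2, 0 °C to rt
Reagents that add atoms: oxalyl bromide, O=C(Br)C(=O)Br
Why: Vilsmeier-type halogenation with carbonyl transposition: the vinylogous-ester carbonyl oxygen at C10 is the nucleophilic site and is acylated, bromide replaces the activated oxygen at C10 by addition–elimination, and a second bromide removes the O-methyl group of the oxocarbenium ion as CH3Br, so bromine ends on C10 and the ketone on C8.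

Step 9
Reactants: 12 (6S)-10-bromochamigra-3,9-dien-8-one
Product: 14 (3R,4R,6S)-10-bromo-3,4-dihydroxychamigr-9-en-8-one, via epoxide 13 (not isolated)
Conditions: mCPBA, NaHCO3, CH2Cl2, 0 °C; then HClO4 (cat.), THF/H2O, rt
Reagents that add atoms: mCPBA, OOC(=O)c1cccc(Cl)c1; water, O
Why: Prilezhaev epoxidation of the only electron-rich alkene, then acid-catalysed trans-diaxial (Fürst–Plattner) hydrolysis: with C11 equatorial and C7 axial on ring B, the epoxide on either face should open to the same diaxial diol (3-OH on the C11 face, 4-OH on the C7 face), so C3 and C4 are fixed relative to C6 without a face-selective epoxidation.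

Step 10
Reactants: 14 (3R,4R,6S)-10-bromo-3,4-dihydroxychamigr-9-en-8-one
Product: 15 (3R,4R,6S)-3,10-dibromo-4-hydroxychamigr-9-en-8-one
Conditions: HBr (33% in AcOH), CH2Cl2, 0 °C
Reagents that add atoms: hydrogen bromide, Br
Why: SN1 substitution of the tertiary alcohol with neighbouring-group participation: ionisation at C3 is assisted by the antiperiplanar axial 4-hydroxyl (protonated epoxide on the C7 face), and bromide opens it at the tertiary carbon from the C11 face, so C3 is brominated with retention while the secondary 4-OH survives.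

Step 11
Reactants: 15 (3R,4R,6S)-3,10-dibromo-4-hydroxychamigr-9-en-8-one
Product: 16 (3S,4S,6R)-4,10-dibromo-3-chlorochamigr-9-en-8-one
Conditions: SOCl2, 2,6-lutidine, CH2Cl2, −20 °C to rt; then ClCH2CH2Cl, 60 °C
Reagents that add atoms: thionyl chloride, O=S(Cl)Cl
Why: Chlorodehydroxylation with anchimeric assistance and 1,2-bromine shift: the axial C3 bromine displaces the antiperiplanar chlorosulfite at C4 to give a bromonium ion on the C11 face, and chloride opens it at tertiary C3 from the C7 face, giving equatorial C4–Br and C3–Cl with the methyl axial; the diaxial regioisomer from attack at C4 comes from the same bromonium ion and should relax to this diequatorial isomer on warming (diaxial-to-diequatorial dihalide rearrangement).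

Step 12
Reactants: 16 (3S,4S,6R)-4,10-dibromo-3-chlorochamigr-9-en-8-one
Product: 19 (3S,4S,6S)-4,10-dibromo-3-chlorochamigra-7(14),9-dien-8-one, via Mannich base 17 (not isolated), via ammonium iodide 18 (not isolated)
Conditions: LiN(SiMe3)2, THF, −78 °C; [CH2=NMe2]I, −78 to 0 °C; then MeI, CH2Cl2, rt; then NaHCO3 (aq)
Reagents that add atoms: Eschenmoser's salt (N,N-dimethylmethyleneiminium iodide), C=[N+](C)C.[I-]
Why: Eschenmoser methylenation: kinetic deprotonation at C7, the only enolisable position, gives the cross-conjugated dienolate, a Mannich reaction adds CH2NMe2, and quaternisation followed by E1cB loss of trimethylamine gives the exocyclic enone; the equatorial bromide and the tertiary chloride have no antiperiplanar ring hydrogen for E2 at −78 °C.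

Step 13
Reactants: 19 (3S,4S,6S)-4,10-dibromo-3-chlorochamigra-7(14),9-dien-8-one
Product: 20 (3S,4S,6S,8R)-4,10-dibromo-3-chlorochamigra-7(14),9-dien-8-ol (target)
Conditions: (S)-1-methyl-3,3-diphenyltetrahydro-1H,3H-pyrrolo[1,2-c][1,3,2]oxazaborole [(S)-Me-CBS] (20 mol%), BH3·SMe2, THF, −40 °C; then MeOH
Reagents that add atoms: none
Why: Corey–Bakshi–Shibata reduction: catalyst-controlled 1,2-hydride delivery to the cross-conjugated ketone, with the C7(=CH2) flank as the large substituent, should set (8R) with the (S)-catalyst; the vinyl bromide, the alkyl halides and the conjugated methylene are not expected to react with borane at this temperature.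

Compound list
1 | methyl isobutyrate | COC(=O)C(C)C | starting material
2 | allyl bromide | C=CCBr | starting material
3 | methyl 2,2-dimethylpent-4-enoate | COC(=O)C(C)(C)CC=C | intermediate
4 | methyl 2,2-dimethyl-4-oxobutanoate | COC(=O)C(C)(C)CC=O | intermediate
5 | methyl 3-formyl-2,2-dimethylbut-3-enoate | COC(=O)C(C)(C)C(=C)C=O | intermediate
6 | isoprene | C=CC(C)=C | starting material
7 | methyl 2-[(1R)-1-formyl-4-methylcyclohex-3-en-1-yl]-2-methylpropanoate | COC(=O)C(C)(C)[C@@]1(C=O)CCC(C)=CC1 | intermediate
8 | methyl 2-[(1S)-1-(2-methoxyprop-1-en-1-yl)-4-methylcyclohex-3-en-1-yl]-2-methylpropanoate (E/Z mixture, not isolated) | COC(=O)C(C)(C)[C@@]1(C=C(C)OC)CCC(C)=CC1 | intermediate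
9 | methyl 2-methyl-2-[(1S)-4-methyl-1-(2-oxopropyl)cyclohex-3-en-1-yl]propanoate | COC(=O)C(C)(C)[C@@]1(CC(C)=O)CCC(C)=CC1 | intermediate
10 | (6S)-5,5,9-trimethylspiro[5.5]undec-8-ene-2,4-dione [(6S)-chamigr-3-ene-8,10-dione] | C1C(=O)CC(=O)C(C)(C)[C@]12CCC(C)=CC2 | intermediate
11 | (6S)-8-methoxychamigra-3,8-dien-10-one | C1C(OC)=CC(=O)C(C)(C)[C@]12CCC(C)=CC2 | intermediate
12 | (6S)-10-bromochamigra-3,9-dien-8-one | C1C(=O)C=C(Br)C(C)(C)[C@]12CCC(C)=CC2 | intermediate
13 | (6S)-10-bromo-3,4-epoxychamigr-9-en-8-one (both epoxide faces, not isolated) | C1C(=O)C=C(Br)C(C)(C)[C@]12CCC3(C)OC3C2 | intermediate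
14 | (3R,4R,6S)-10-bromo-3,4-dihydroxychamigr-9-en-8-one | C1C(=O)C=C(Br)C(C)(C)[C@]12CC[C@@](C)(O)[C@H](O)C2 | intermediate
15 | (3R,4R,6S)-3,10-dibromo-4-hydroxychamigr-9-en-8-one | C1C(=O)C=C(Br)C(C)(C)[C@]12CC[C@@](C)(Br)[C@H](O)C2 | intermediate
16 | (3S,4S,6R)-4,10-dibromo-3-chlorochamigr-9-en-8-one (C6 unchanged in space; the descriptor changes because C5 now outranks C7) | C1C(=O)C=C(Br)C(C)(C)[C@]12CC[C@](C)(Cl)[C@@H](Br)C2 | intermediate
17 | (3S,4S)-4,10-dibromo-3-chloro-14-(dimethylamino)chamigr-9-en-8-one (C7 epimers, not isolated) | CN(C)CC1C(=O)C=C(Br)C(C)(C)[C@]12CC[C@](C)(Cl)[C@@H](Br)C2 | intermediate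
18 | 14-(trimethylammonio) analogue of 17, iodide (not isolated) | C[N+](C)(C)CC1C(=O)C=C(Br)C(C)(C)[C@]12CC[C@](C)(Cl)[C@@H](Br)C2.[I-] | intermediate
19 | (3S,4S,6S)-4,10-dibromo-3-chlorochamigra-7(14),9-dien-8-one | C=C1C(=O)C=C(Br)C(C)(C)[C@]12CC[C@](C)(Cl)[C@@H](Br)C2 | intermediate
20 | (3S,4S,6S,8R)-4,10-dibromo-3-chlorochamigra-7(14),9-dien-8-ol | C=C1[C@H](O)C=C(Br)C(C)(C)[C@]12CC[C@](C)(Cl)[C@@H](Br)C2 | target

Total step count: 13. Longest linear sequence: 13 steps (from methyl isobutyrate; the route is fully linear).

Steps most likely to fail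

Step 11. The tertiary bromide of 15 may lose HBr during activation, or the bromonium ion may be captured at C4 and the resulting diaxial 3-bromo-4-chloro isomer may not equilibrate. Fallback, from 15 back to 16: K2CO3 in acetonitrile closes 15 to the epoxide on the C7 face, (3S,4R,6S)-epoxide F7, by antiperiplanar displacement of the tertiary bromide by the C4 alkoxide. Li2NiBr4 in THF then opens it at the less substituted C4 with inversion to the trans-diequatorial bromohydrin F8; opening at C3 only returns 15. The tertiary alcohol of F8 is finally converted to the chloride with retention (SOCl2, CH2Cl2, 0 °C, or conc. HCl), because the C4 bromine bridges the C11 face of the C3 cation and chloride enters from the C7 face, which gives 16.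

Step 4. The tertiary alkyl group on the dienophile α-carbon and the nearby ester carbonyl may disturb the binding of the enal to the boron catalyst, so that facial discrimination, and with it the enantiomeric purity at C6, is eroded. Fallback, from 5 and 6 back to 7: the cycloaddition is run with an achiral Lewis acid (Me2AlCl, CH2Cl2, −78 °C) to give racemic aldehyde F1. This is condensed with (1R,2R)-N,N'-dimethyl-1,2-diphenylethane-1,2-diamine (toluene, 4 Å MS) to the diastereomeric imidazolidines, (1R)-aminal F2 and (1S)-aminal F3. They are separated by chromatography or crystallisation, and F2 is hydrolysed (dilute aqueous HCl, Et2O) to 7 with recovery of the diamine.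

Step 5. Addition of the fully substituted ylide carbon to the neopentyl-type aldehyde may stall, because the oxaphosphetane must form between two congested carbons, and 7 would be returned. Fallback, from 7 back to 9: the smaller ylide Ph3P=CHOMe (from [Ph3PCH2OMe]Cl and KN(SiMe3)2, THF) gives enol ether F4, and aqueous acid gives the homologous aldehyde F5. MeMgBr (THF, −78 °C) adds to the aldehyde in preference to the hindered ester to give secondary alcohol F6, and Dess–Martin oxidation gives 9.

Further compounds
F1 | step 4 | rac-methyl 2-(1-formyl-4-methylcyclohex-3-en-1-yl)-2-methylpropanoate | COC(=O)C(C)(C)C1(C=O)CCC(C)=CC1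
F2 | step 4 | methyl 2-[(1R)-1-[(4R,5R)-1,3-dimethyl-4,5-diphenylimidazolidin-2-yl]-4-methylcyclohex-3-en-1-yl]-2-methylpropanoate | COC(=O)C(C)(C)[C@@]1(C2N(C)[C@H](c3ccccc3)[C@@H](c3ccccc3)N2C)CCC(C)=CC1
F3 | step 4 | methyl 2-[(1S)-1-[(4R,5R)-1,3-dimethyl-4,5-diphenylimidazolidin-2-yl]-4-methylcyclohex-3-en-1-yl]-2-methylpropanoate | COC(=O)C(C)(C)[C@]1(C2N(C)[C@H](c3ccccc3)[C@@H](c3ccccc3)N2C)CCC(C)=CC1
F4 | step 5 | methyl 2-[(1S)-1-(2-methoxyethenyl)-4-methylcyclohex-3-en-1-yl]-2-methylpropanoate (E/Z mixture) | COC(=O)C(C)(C)[C@@]1(C=COC)CCC(C)=CC1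
F5 | step 5 | methyl 2-methyl-2-[(1S)-4-methyl-1-(2-oxoethyl)cyclohex-3-en-1-yl]propanoate | COC(=O)C(C)(C)[C@@]1(CC=O)CCC(C)=CC1
F6 | step 5 | methyl 2-[(1S)-1-(2-hydroxypropyl)-4-methylcyclohex-3-en-1-yl]-2-methylpropanoate (carbinol epimers) | COC(=O)C(C)(C)[C@@]1(CC(C)O)CCC(C)=CC1
F7 | step 11 | (3S,4R,6S)-10-bromo-3,4-epoxychamigr-9-en-8-one (epoxide on the C7 face) | C1C(=O)C=C(Br)C(C)(C)[C@]12CC[C@]3(C)O[C@@H]3C2
F8 | step 11 | (3S,4S,6R)-4,10-dibromo-3-hydroxychamigr-9-en-8-one | C1C(=O)C=C(Br)C(C)(C)[C@]12CC[C@](C)(O)[C@@H](Br)C2
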